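In a one-step world the flask stops when one partner is gone, and a division of charges gives the end. Here I supposed that each coupling costs two free base: one frees the nucleophile from its protonated form, the other takes up the acid set free.

| flask | electrophile | free base | protonated nucleophile | remark | time |
|---|---|---|---|---|---|
| east | 15 mM | 15 mM | 11 mM (fed, over 1.0 min) | run made earlier |  |
| north-east | 15 mM | 15 mM | 7.9 mM (fed, over 1.0 min) | run made earlier |  |
| grey | 15 mM | 15.0 mM | 15.8 mM (fed, over 1.0 min) |  | 50 min |
| violet | 15 mM | 30.0 mM | 15.8 mM (fed, over 1.0 min) |  | 50 min |

| run | time / min | electrophile / % | target / % |
|---|---|---|---|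
| east | 1.33 | 67 | 34 |
| east | 2.50 | 56 | 47 |
| east | 4.00 | 48 | 52 |
| east | 6.00 | 50 | 48 |
| east | 10.0 | 45 | 54 |
| east | 20.0 | 34 | 57 |
| north-east | 1.33 | 75 | 29 |
| north-east | 2.50 | 64 | 40 |
| north-east | 4.00 | 56 | 45 |
| north-east | 6.00 | 49 | 46 |
| north-east | 10.0 | 50 | 50 |
| north-east | 20.0 | 48 | 54 |

(scatter of a reading: 1.5 percentage points)

- what was read earlier has a scatter of 1.5 percentage points, one standard deviation
- a reading or a percentage of target counts all its forms, free or not
- no earlier run changes the charge of free base; that part of a forecast is a guess

- part of the electrophile that has reacted at the end, grey
- part of the electrophile that has reacted at the end, violet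
- what raising the concentration of free base from its lowest to its highest value here does to the part of the electrophile that has reacted (changes below 5 percentage points count as none) (no change / it falls / it rises)

So I folded the charges into one number for each flask:

φ, grey = smaller of 1.05 (protonated nucleophile per electrophile) and 0.500 (free base per electrophile, divided by two) = 0.500

φ, violet = smaller of 1.05 and 1.00 = 1.00

This φ, the fraction of the electrophile charged that on this supposition the charges allow to react, makes free base the limiting reagent in grey.

Then I tested it. East and north-east both have φ = 0.500, and east had reacted 52.0% at 4.00 min. But at 20.0 min east stood at 66.0% and north-east at 52.0%, a gap of 14 percentage points against a scatter of 1.5 points. So one number was not enough: φ marked where the fast stage ended, not what followed. I expected violet near its φ and grey somewhere above its own, so a rise.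

The forecast gave grey 70%, violet 97%, and for the trend: it rises. Its ground was "a demand of two base equivalents per coupling".

The flasks gave grey 88.2%, violet 98.3%, and for the trend: it rises, by 10 points.

    electrophile + nucleophile → acid set free + target (k = 76.0 /M/min)
    free base + target ⇌ idle adduct, settled at all times (K = 200 /M)
    nucleophile + acid set free ⇌ protonated nucleophile, settled at all times (K = 35000 /M)
    acid set free + free base ⇌ salt of the base, settled at all times (K = 1.30 × 10⁶ /M)
    electrophile + acid set free → side product (k = 15.0 /M/min)
    crystals ⇌ target, rate k6*(cs6 - [target]) while solid is left; crystals form when [target] > cs6 (solubility = 1.00 mM, k = 1.50 /min)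

Violet ended close to its φ of 1.00, while grey passed its φ of 0.500 by 38 points, holding target 65.4% and side product 22.8%. A neighbouring flask is violet with 9.5 mM of protonated nucleophile, so its φ is 0.633, now set by the protonated nucleophile. In that neighbouring flask the electrophile reacted to 63.4%, with side product at 0.0439%. At the end of that neighbouring flask protonated nucleophile stood at 0%, and 31% of the free base charged was left.

The data were generated by integration from invented constants, and the scatter is random.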